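## Retrosynthetic overview

1. Feature: the target has one ring, a cyclohexene (C1 heptenyl, C2 amide, C3 pentyl, C4=C5, C6 amide). Its C2 carbonyl is γ,δ-unsaturated relative to C4=C5 through the C2–C3 bond, and the C2 and C3 groups are cis. This is the retron of an ester-enolate [3,3] shift.
2. 22 ⇒ diacid 20 (both amide C–N bonds, last step) ⇒ cut C2–C3 and rejoin C5 to oxygen ⇒ all-trans 6-alkenyl δ-lactone 16. Its C6 carboxyl is carried free (as a silyl ester in the flask), not as an alkyl ester.
3. 16 ⇒ δ-hydroxy ester 15 ⇒ auxiliary-controlled syn aldol of imide 9 with (E)-oct-2-enal 10, which sets C6 and the relay carbinol centre.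
4. 9 ⇒ half-ester 6 ⇒ (R)-4-heptenyl-δ-valerolactone 3 ⇒ Rh/BINAP conjugate addition of alkenylboronic acid 1 to dihydropyranone 2, which sets C1.
5. Ring order: the lactone of 3 (opened again in step 2), then the lactone of 16 (step 7), then the cyclohexene (step 8, at the expense of that lactone).

Key step: step 8

Assumption: the facial sense of Rh/BINAP transfer of an alkenyl group to 2 is taken to follow that known for cyclic enones and for aryl transfer to this lactone ((S)-ligand gives the (S)-adduct), hence (R)-BINAP for (R)-3.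

## Route

Step 1
Reactants: 1 (E)-hept-1-en-1-ylboronic acid; 2 5,6-dihydro-2H-pyran-2-one
Product: 3 (4R)-4-[(E)-hept-1-en-1-yl]oxan-2-one
Conditions: Rh(acac)(C2H4)2 (3 mol %), (R)-BINAP, 1 (excess), dioxane/H2O 10:1, 100 °C
Reagents that add atoms: none
Why: Hayashi–Miyaura asymmetric 1,4-addition, in which the alkenyl complex of monovalent rhodium with (R)-BINAP carbometalates the lactone C=C on the face the ligand leaves open, which should set the future C1 centre as (R) and transfer the (E)-alkene with retention.

Step 2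
Reactants: 3 (4R)-4-[(E)-hept-1-en-1-yl]oxan-2-one
Product: 4 methyl (3R,4E)-3-(2-hydroxyethyl)dec-4-enoate
Conditions: MeOH, cat. H2SO4, rt; solid NaHCO3, cold concentration, used at once
Reagents that add atoms: methanol, CO
Why: Acid-catalysed ring-opening transesterification in a large excess of methanol shifts the lactone/hydroxy ester equilibrium to 4, differentiates the two arms of the untouched stereocentre, and neutralisation before evaporation keeps the ring from closing again.

Step 3
Reactants: 4 methyl (3R,4E)-3-(2-hydroxyethyl)dec-4-enoate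
Product: 6 (3R,4E)-3-(2-methoxy-2-oxoethyl)dec-4-enoic acid, via aldehyde 5 (not isolated)
Conditions: TEMPO (20 mol %), PhI(OAc)2 (2.2 equiv), MeCN/H2O 1:1, 0 °C → rt
Reagents that add atoms: water, O
Why: TEMPO/PhI(OAc)2 oxidation in aqueous acetonitrile takes the primary alcohol through aldehyde 5 and its hydrate to the acid under conditions that leave the alkene, the ester and the non-enolisable stereocentre alone.

Step 4
Reactants: 6 (3R,4E)-3-(2-methoxy-2-oxoethyl)dec-4-enoic acid; 7 (4R)-4-benzyl-1,3-oxazolidin-2-one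
Product: 9 methyl (3R,4E)-3-{2-[(4R)-4-benzyl-2-oxo-1,3-oxazolidin-3-yl]-2-oxoethyl}dec-4-enoate, via mixed pivalic anhydride 8 (not isolated)
Conditions: t-BuCOCl, Et3N, THF, −20 °C; then 7, LiCl, −20 °C → rt
Reagents that add atoms: pivaloyl chloride, CC(C)(C)C(=O)Cl (its acyl group is held only in 8)
Why: N-Acylation of the oxazolidinone through the mixed pivalic anhydride takes place at the less hindered carbonyl of 8 and is mild enough that the half-ester should not scramble through a cyclic anhydride, so the C1 centre keeps its integrity.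

Step 5
Reactants: 9 methyl (3R,4E)-3-{2-[(4R)-4-benzyl-2-oxo-1,3-oxazolidin-3-yl]-2-oxoethyl}dec-4-enoate; 10 (E)-oct-2-enal
Product: 13 methyl (3R,4E)-3-{(2R,3S,4E)-1-[(4R)-4-benzyl-2-oxo-1,3-oxazolidin-3-yl]-3-hydroxy-1-oxodec-4-en-2-yl}dec-4-enoate, via (Z)-boron enolate 11 (not isolated), via boron aldolate 12 (not isolated)
Conditions: n-Bu2BOTf, Et3N, CH2Cl2, −78 → 0 °C; 10, −78 → 0 °C; pH 7 buffer, MeOH, 30 % H2O2, 0 °C
Reagents that add atoms: dibutylboron triflate, CCCCB(CCCC)OS(=O)(=O)C(F)(F)F (boron and butyl groups are held only in 11 and 12)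
Why: Evans syn aldol, in which the (Z)-boron enolate reacts through a Zimmerman–Traxler chair on the face away from the benzyl group, so the auxiliary sets the future C6 centre (R) and the carbinol (S) whatever the bias of the β-centre, and this syn pair is exactly the trans relationship needed in the lactone, so no base equilibration next to a β-acyloxy group is needed.

Step 6
Reactants: 13 methyl (3R,4E)-3-{(2R,3S,4E)-1-[(4R)-4-benzyl-2-oxo-1,3-oxazolidin-3-yl]-3-hydroxy-1-oxodec-4-en-2-yl}dec-4-enoate
Product: 15 (2R,3S,4E)-3-hydroxy-2-[(3R,4E)-1-methoxy-1-oxodec-4-en-3-yl]dec-4-enoic acid, via peroxy acid 14 (not isolated)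
Conditions: LiOH, H2O2, THF/H2O 4:1, 0 °C; aq. Na2SO3; 1 M HCl to pH 3
Reagents that add atoms: hydrogen peroxide, OO
Why: Hydroperoxide cleavage of the imide, in which the α-effect nucleophile attacks the exocyclic carbonyl at 0 °C faster than hydroxide touches the methyl ester and without retro-aldol or epimerisation, sulfite then reduces 14, and any ester hydrolysed in passing still converges on 16 in step 7.

Step 7
Reactants: 15 (2R,3S,4E)-3-hydroxy-2-[(3R,4E)-1-methoxy-1-oxodec-4-en-3-yl]dec-4-enoic acid
Product: 16 (2S,3R,4R)-2,4-bis[(E)-hept-1-en-1-yl]-6-oxooxane-3-carboxylic acid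
Conditions: camphorsulfonic acid (5 mol %), 4 Å MS, CH2Cl2, rt
Reagents that add atoms: none
Why: Acid-catalysed lactonisation (6-exo-trig transesterification) of the δ-hydroxy ester exchanges only the acyl C–O bond, so the carbinol configuration is retained, and it is driven by uptake of methanol and by a chair with all three substituents equatorial, while the β-lactone from the free carboxyl is too strained to compete.

Step 8
Reactants: 16 (2S,3R,4R)-2,4-bis[(E)-hept-1-en-1-yl]-6-oxooxane-3-carboxylic acid
Product: 20 (1R,2R,3S,6R)-2-[(E)-hept-1-en-1-yl]-6-pentylcyclohex-4-ene-1,3-dicarboxylic acid, via dilithio enolate carboxylate 17 (not isolated), via bis-silyl ketene acetal 18 (not isolated), via bis-silyl diester 19 (not isolated)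
Conditions: LiN(i-Pr)2 (2.3 equiv), THF/DMPU, −78 °C; TBSCl (2.6 equiv), −78 °C → rt; pentane, filter; toluene, 110 °C; 1 M HCl, THF, rt
Reagents that add atoms: LiN(i-Pr)2, [Li+].CC(C)[N-]C(C)C (lithium is held only in 17); tert-butyldimethylsilyl chloride, CC(C)(C)[Si](C)(C)Cl (silyl groups are held only in 18 and 19)
Why: The first equivalent of base makes the lithium carboxylate at the future C6, which blocks deprotonation there and with it β-elimination of the lactone oxygen, so the second equivalent takes a proton only from the lactone CH2 and double O-silylation gives 18, a cyclic allyl silyl ketene acetal. At 110 °C 18 undergoes a concerted suprafacial [3,3] shift in which the ketene acetal carbon bonds to the far carbon of the (E)-alkenyl group (new C2–C3 bond), the allylic C5–O bond breaks and the alkene moves to C4=C5; this is the Ireland–Claisen rearrangement in its ring-contraction form, known for silyl ketene acetals of 6-alkenyl δ-lactones. Closure of the cyclohexene is thus pericyclic: the C1–C6 unit ties atoms 1 and 4 of the six-atom array together, a chair cannot be reached, and the shift passes through a boat shaped like bicyclo[2.2.2]octane with the alkenyl group axial. C2 is controlled by the (S)-carbinol centre, because the new bond can form only on the lactone face that carries the alkenyl group, which leaves the new carboxyl trans to the C1 heptenyl and cis to the C6 carboxyl. C3 is controlled by the (E)-geometry of the migrating alkene together with the ring-fixed ketene acetal geometry, which in the boat turn the pentyl group to the side of the new carboxyl (cis), while C1 and C6 are spectators and the carbinol chirality is consumed. The step needs site-selective enolisation (secured by the carboxylate), O- rather than C-silylation (TBSCl with DMPU) and a single [3,3] channel (the C1 heptenyl stands 1,4 to the ketene acetal and cannot take part), and dilute acid then cleaves both silyl esters without base, so the allylic C6–H is not put at risk.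

Step 9
Reactants: 20 (1R,2R,3S,6R)-2-[(E)-hept-1-en-1-yl]-6-pentylcyclohex-4-ene-1,3-dicarboxylic acid; 21 isobutylamine
Product: 22 (1R,2R,3S,6R)-2-[(E)-hept-1-en-1-yl]-N1,N3-bis(2-methylpropyl)-6-pentylcyclohex-4-ene-1,3-dicarboxamide
Conditions: 21 (3 equiv), DIC (2.4 equiv), HOBt (2.4 equiv), CH2Cl2, 0 °C → rt
Reagents that add atoms: none
Why: Carbodiimide/HOBt amide coupling with an unhindered primary amine, run from 0 °C without tertiary amine base so that the allylic C6–H of the activated ester is not removed, and with both carboxyls equatorial in the favoured half-chair, which disfavours a bridged anhydride or imide.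

## Compound list

1 | (E)-hept-1-en-1-ylboronic acid | CCCCC/C=C/B(O)O | starting material
2 | 5,6-dihydro-2H-pyran-2-one | O=C1C=CCCO1 | starting material
3 | (4R)-4-[(E)-hept-1-en-1-yl]oxan-2-one | O=C1C[C@H](/C=C/CCCCC)CCO1 | intermediate
4 | methyl (3R,4E)-3-(2-hydroxyethyl)dec-4-enoate | COC(=O)C[C@H](/C=C/CCCCC)CCO | intermediate
5 | methyl (3R,4E)-3-(2-oxoethyl)dec-4-enoate (not isolated) | COC(=O)C[C@H](/C=C/CCCCC)CC=O | intermediate
6 | (3R,4E)-3-(2-methoxy-2-oxoethyl)dec-4-enoic acid | COC(=O)C[C@H](/C=C/CCCCC)CC(=O)O | intermediate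
7 | (4R)-4-benzyl-1,3-oxazolidin-2-one | O=C1N[C@H](Cc2ccccc2)CO1 | starting material
8 | mixed anhydride of 6 with pivalic acid, configuration as in 6 (not isolated) | COC(=O)C[C@H](/C=C/CCCCC)CC(=O)OC(=O)C(C)(C)C | intermediate
9 | methyl (3R,4E)-3-{2-[(4R)-4-benzyl-2-oxo-1,3-oxazolidin-3-yl]-2-oxoethyl}dec-4-enoate | COC(=O)C[C@H](/C=C/CCCCC)CC(=O)N1[C@H](Cc2ccccc2)COC1=O | intermediate
10 | (E)-oct-2-enal | CCCCC/C=C/C=O | starting material
11 | (Z)-dibutylboron enolate of 9 (not isolated) | COC(=O)C[C@H](/C=C/CCCCC)/C=C(\OB(CCCC)CCCC)N1[C@H](Cc2ccccc2)COC1=O | intermediate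
12 | O-dibutylboryl derivative of 13 (not isolated) | COC(=O)C[C@H](/C=C/CCCCC)[C@@H](C(=O)N1[C@H](Cc2ccccc2)COC1=O)[C@@H](OB(CCCC)CCCC)/C=C/CCCCC | intermediate
13 | methyl (3R,4E)-3-{(2R,3S,4E)-1-[(4R)-4-benzyl-2-oxo-1,3-oxazolidin-3-yl]-3-hydroxy-1-oxodec-4-en-2-yl}dec-4-enoate | COC(=O)C[C@H](/C=C/CCCCC)[C@@H](C(=O)N1[C@H](Cc2ccccc2)COC1=O)[C@@H](O)/C=C/CCCCC | intermediate
14 | peroxy acid corresponding to 15 (not isolated) | COC(=O)C[C@H](/C=C/CCCCC)[C@@H](C(=O)OO)[C@@H](O)/C=C/CCCCC | intermediate
15 | (2R,3S,4E)-3-hydroxy-2-[(3R,4E)-1-methoxy-1-oxodec-4-en-3-yl]dec-4-enoic acid | COC(=O)C[C@H](/C=C/CCCCC)[C@@H](C(=O)O)[C@@H](O)/C=C/CCCCC | intermediate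
16 | (2S,3R,4R)-2,4-bis[(E)-hept-1-en-1-yl]-6-oxooxane-3-carboxylic acid (all-trans; key-step precursor) | O=C1C[C@H](/C=C/CCCCC)[C@@H](C(=O)O)[C@H](/C=C/CCCCC)O1 | intermediate
17 | dilithium salt of 16: lactone enolate and carboxylate, configuration as in 16 (not isolated) | [Li+].[Li+].[O-]C1=C[C@H](/C=C/CCCCC)[C@@H](C(=O)[O-])[C@H](/C=C/CCCCC)O1 | intermediate
18 | tert-butyldimethylsilyl 6-(tert-butyldimethylsilyloxy)-2,4-bis[(E)-hept-1-enyl]-3,4-dihydro-2H-pyran-3-carboxylate, spatial arrangement as in 16 (not isolated) | CC(C)(C)[Si](C)(C)OC1=C[C@H](/C=C/CCCCC)[C@@H](C(=O)O[Si](C)(C)C(C)(C)C)[C@H](/C=C/CCCCC)O1 | intermediate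
19 | bis(tert-butyldimethylsilyl) ester of 20 (not isolated) | CCCCC/C=C/[C@H]1[C@H](C(=O)O[Si](C)(C)C(C)(C)C)[C@H](CCCCC)C=C[C@@H]1C(=O)O[Si](C)(C)C(C)(C)C | intermediate
20 | (1R,2R,3S,6R)-2-[(E)-hept-1-en-1-yl]-6-pentylcyclohex-4-ene-1,3-dicarboxylic acid (key-step product) | CCCCC/C=C/[C@H]1[C@H](C(=O)O)[C@H](CCCCC)C=C[C@@H]1C(=O)O | intermediate
21 | isobutylamine (2-methylpropan-1-amine) | CC(C)CN | starting material
22 | (1R,2R,3S,6R)-2-[(E)-hept-1-en-1-yl]-N1,N3-bis(2-methylpropyl)-6-pentylcyclohex-4-ene-1,3-dicarboxamide (CNP0480883.2) | CCCCC/C=C/[C@H]1[C@H](C(=O)NCC(C)C)[C@H](CCCCC)C=C[C@@H]1C(=O)NCC(C)C | target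

## Step count and risks

Total step count: 9. Longest linear sequence: 9 steps (2 → 22).

Steps most likely to fail:

**Step 8.**
- The dilithio species may aggregate or stay out of solution, so that enolisation is incomplete.
- Silyl groups may be lost to adventitious water before the rearrangement temperature is reached.
- Passage through the boat needs all three ring substituents axial and may be slow enough for thermal decay of the ketene acetal to compete.

The fallback uses covalent protection, an isolated ketene acetal and stepwise amide formation. It sets out from 16 and comes back at 22. Me3SiCHN2 in toluene/MeOH should convert 16 into methyl (2S,3R,4R)-2,4-bis[(E)-hept-1-enyl]-6-oxooxane-3-carboxylate F1. LiN(i-Pr)2 added to F1 in the presence of TBSCl at −95 °C should enolise the lactone CH2 faster than the hindered tertiary ester C–H. This gives methyl 6-(tert-butyldimethylsilyloxy)-2,4-bis[(E)-hept-1-enyl]-3,4-dihydro-2H-pyran-3-carboxylate F2, a neutral compound that can be freed from salts by pentane extraction. Thermolysis of F2 in xylene at 140 °C should give the tert-butyldimethylsilyl ester F3. Dilute acid then releases 6-[(E)-hept-1-enyl]-5-(methoxycarbonyl)-2-pentylcyclohex-3-ene-1-carboxylic acid F4. DIC/HOBt coupling of F4 with 21 gives the mono-amide methyl ester F5. AlMe3-mediated aminolysis of F5 with 21 turns the remaining ester directly into the second amide of 22, so the allylic ester is never saponified.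

**Step 1.**
- Protodeboronation of the alkenylboronic acid may outrun addition to the sluggish lactone.
- Facial selectivity for alkenyl transfer may be eroded.

The fallback separates C–C bond formation from enantioselection. It sets out from 1 and comes back at 6. The achiral and much more active [Rh(OH)(cod)]2 in dioxane/H2O near rt should add 1 to commercial dimethyl (E)-pent-2-enedioate and give the prochiral dimethyl 3-[(E)-hept-1-enyl]pentanedioate F6. LiOH gives 3-[(E)-hept-1-enyl]pentanedioic acid F7, and warm Ac2O closes 4-[(E)-hept-1-enyl]oxane-2,6-dione F8. Catalytic desymmetrising methanolysis of F8 with (DHQ)2AQN (MeOH, Et2O, −40 °C) is expected to give (R)-6, by analogy with quinine-type opening of 3-alkylglutaric anhydrides. The pseudoenantiomeric (DHQD)2AQN is at hand should the sense prove opposite.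

**Step 9.**
- Activation of the allylic C6 carboxyl may lead to epimerisation or to migration of the ring alkene into conjugation.
- The C2 carboxyl, flanked by two substituents, may divert to the N-acylurea.

The fallback installs the sensitive amide before the ring exists. It sets out from 15 and comes back at 22. DIC/HOBt coupling of 15 with 21 gives methyl (3R,4E)-3-[(2R,3S,4E)-3-hydroxy-1-(isobutylamino)-1-oxodec-4-en-2-yl]dec-4-enoate F9, at a stage where the α-centre is not allylic. Lactonisation as in step 7 gives (2S,3R,4R)-2,4-bis[(E)-hept-1-enyl]-N-isobutyl-6-oxooxane-3-carboxamide F10. The ring contraction of step 8 is then run with one further equivalent each of base and TBSCl, so that N–H is deprotonated first and shields its α-C–H, and the mixture is kept at −78 °C until silylated. After acidic work-up this should give 6-[(E)-hept-1-enyl]-5-(isobutylcarbamoyl)-2-pentylcyclohex-3-ene-1-carboxylic acid F11. Only its non-allylic carboxyl then has to be coupled with 21 to reach 22.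

## Further compounds

F1 | step 8 | methyl (2S,3R,4R)-2,4-bis[(E)-hept-1-enyl]-6-oxooxane-3-carboxylate | O=C1C[C@H](/C=C/CCCCC)[C@@H](C(=O)OC)[C@H](/C=C/CCCCC)O1
F2 | step 8 | methyl 6-(tert-butyldimethylsilyloxy)-2,4-bis[(E)-hept-1-enyl]-3,4-dihydro-2H-pyran-3-carboxylate, spatial arrangement as in F1 | CC(C)(C)[Si](C)(C)OC1=C[C@H](/C=C/CCCCC)[C@@H](C(=O)OC)[C@H](/C=C/CCCCC)O1
F3 | step 8 | tert-butyldimethylsilyl ester of F4 | CCCCC/C=C/[C@H]1[C@H](C(=O)O[Si](C)(C)C(C)(C)C)[C@H](CCCCC)C=C[C@@H]1C(=O)OC
F4 | step 8 | 6-[(E)-hept-1-enyl]-5-(methoxycarbonyl)-2-pentylcyclohex-3-ene-1-carboxylic acid, configuration as in 20 | CCCCC/C=C/[C@H]1[C@H](C(=O)O)[C@H](CCCCC)C=C[C@@H]1C(=O)OC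
F5 | step 8 | methyl 6-[(E)-hept-1-enyl]-5-(isobutylcarbamoyl)-4-pentylcyclohex-2-ene-1-carboxylate, configuration as in 22 | CCCCC/C=C/[C@H]1[C@H](C(=O)NCC(C)C)[C@H](CCCCC)C=C[C@@H]1C(=O)OC
F6 | step 1 | dimethyl 3-[(E)-hept-1-enyl]pentanedioate | COC(=O)CC(/C=C/CCCCC)CC(=O)OC
F7 | step 1 | 3-[(E)-hept-1-enyl]pentanedioic acid | OC(=O)CC(/C=C/CCCCC)CC(=O)O
F8 | step 1 | 4-[(E)-hept-1-enyl]oxane-2,6-dione | O=C1CC(/C=C/CCCCC)CC(=O)O1
F9 | step 9 | methyl (3R,4E)-3-[(2R,3S,4E)-3-hydroxy-1-(isobutylamino)-1-oxodec-4-en-2-yl]dec-4-enoate | COC(=O)C[C@H](/C=C/CCCCC)[C@@H](C(=O)NCC(C)C)[C@@H](O)/C=C/CCCCC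
F10 | step 9 | (2S,3R,4R)-2,4-bis[(E)-hept-1-enyl]-N-isobutyl-6-oxooxane-3-carboxamide | O=C1C[C@H](/C=C/CCCCC)[C@@H](C(=O)NCC(C)C)[C@H](/C=C/CCCCC)O1
F11 | step 9 | 6-[(E)-hept-1-enyl]-5-(isobutylcarbamoyl)-2-pentylcyclohex-3-ene-1-carboxylic acid, configuration as in 22 | CCCCC/C=C/[C@H]1[C@H](C(=O)O)[C@H](CCCCC)C=C[C@@H]1C(=O)NCC(C)C
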